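**Retrosynthetic overview**
- Ring C is the only ring made and is closed last: the C4–C4a bond comes from an intramolecular Friedel–Crafts acylation of (3S)-3-(3,4,5-trimethoxyphenoxy)-3-(3,4,5-trimethoxyphenyl)propanoic acid. Rings A and B are bought (3,4,5-trimethoxyphenol, 3,4,5-trimethoxybenzyl chloride).
- The acid comes from oxidative cleavage of the propenyl end of a homoallylic aryl ether; the O1–C2 bond comes from a Mitsunobu inversion of an (R)-benzylic alcohol.
- The C2–C3 bond and the C2 stereocentre come from a [2,3]-Wittig rearrangement of a 3,4,5-trimethoxybenzyl ether of (S)-but-3-en-2-ol; the bought C–O centre is relayed to the new carbinol carbon and destroyed.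
- The ether comes from a Williamson coupling of the two bought pieces.

Assumption: (S)-but-3-en-2-ol is bought enantiopure (≥98% ee, catalogue compound with the configuration of (S)-lactate), and a one-flask operation counts as one step.

**Route**

Step 1
Reactants: 1 (S)-but-3-en-2-ol; 2 5-(chloromethyl)-1,2,3-trimethoxybenzene
Product: 4 5-{[(2S)-but-3-en-2-yloxy]methyl}-1,2,3-trimethoxybenzene, via sodium alkoxide 3 (not isolated)
Conditions: NaH (1.2 equiv), DMF, 0 °C → rt
Reagents that add atoms: none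
Why: Williamson ether synthesis (SN2 of the alkoxide on the benzylic chloride); no bond at the stereocentre is broken, so the (S) centre is carried over intact.

Step 2
Reactants: 4 5-{[(2S)-but-3-en-2-yloxy]methyl}-1,2,3-trimethoxybenzene
Product: 7 (1R,3E)-1-(3,4,5-trimethoxyphenyl)pent-3-en-1-ol, via benzylic organolithium 5 (not isolated), via lithium alkoxide 6 (not isolated)
Conditions: n-BuLi (1.3 equiv), THF, −78 °C, 3 h; then H2O; minor (Z)-isomer removed on AgNO3-impregnated silica
Reagents that add atoms: none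
Why: Benzylic α-lithiation triggers a [2,3]-Wittig sigmatropic rearrangement through a five-membered envelope transition state in which the allylic methyl (giving the E-alkene) and the aryl group lie exo and trans to each other, so the (S) C–O centre is relayed to the new (R) carbinol carbon as the C2–C3 bond forms.

Step 3
Reactants: 7 (1R,3E)-1-(3,4,5-trimethoxyphenyl)pent-3-en-1-ol; 8 3,4,5-trimethoxyphenol
Product: 10 1,2,3-trimethoxy-5-[(1S,3E)-1-(3,4,5-trimethoxyphenoxy)pent-3-en-1-yl]benzene, via alkoxyphosphonium phenoxide 9 (not isolated)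
Conditions: PPh3 (1.5 equiv), DIAD (1.5 equiv), toluene, 0 °C → rt
Reagents that add atoms: none
Why: Mitsunobu etherification: the phenoxide displaces the alkoxyphosphonium group by SN2 with inversion, turning the (R) carbinol into the (S) aryl ether that becomes C2 (the 3,4,5-trimethoxyphenyl group is not a strong cation stabiliser, which disfavours ionisation).

Step 4
Reactants: 10 1,2,3-trimethoxy-5-[(1S,3E)-1-(3,4,5-trimethoxyphenoxy)pent-3-en-1-yl]benzene
Product: 12 (3S)-3-(3,4,5-trimethoxyphenoxy)-3-(3,4,5-trimethoxyphenyl)propanoic acid, via aldehyde 11 (not isolated)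
Conditions: OsO4 (1 mol%), 2KHSO5·KHSO4·K2SO4 (Oxone, 4 equiv of KHSO5), DMF, rt, 3 h
Reagents that add atoms: potassium peroxymonosulfate KHSO5 (active salt of Oxone), [K+].[O-]S(=O)(=O)OO
Why: OsO4-catalysed oxidative cleavage of the alkene with peroxymonosulfate gives the aldehyde, which is oxidised on to the acid in the same flask (the C2 fragment ends as acetic acid); the base-sensitive β-aryloxy aldehyde is never handled and the stereocentre is not touched.

Step 5
Reactants: 12 (3S)-3-(3,4,5-trimethoxyphenoxy)-3-(3,4,5-trimethoxyphenyl)propanoic acid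
Product: 14 (2S)-5,6,7-trimethoxy-2-(3,4,5-trimethoxyphenyl)-2,3-dihydro-4H-chromen-4-one, via mixed anhydride 13 (not isolated)
Conditions: TFAA (2 equiv), CH2Cl2, 0 °C → rt; cold aq. NaHCO3 quench; recrystallisation from EtOH
Reagents that add atoms: none
Why: Intramolecular Friedel–Crafts acylation: the mixed anhydride acylates the very electron-rich phenoxy ring ortho to the ether oxygen (both ortho positions are equivalent), closing ring C with the 5,6,7-trimethoxy pattern while no bond at C2 is broken.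

**Compound list**
1 | (S)-but-3-en-2-ol | C[C@H](O)C=C | starting material
2 | 5-(chloromethyl)-1,2,3-trimethoxybenzene (3,4,5-trimethoxybenzyl chloride) | COc1cc(CCl)cc(OC)c1OC | starting material
3 | sodium (2S)-but-3-en-2-olate | C[C@H]([O-])C=C.[Na+] | intermediate
4 | 5-{[(2S)-but-3-en-2-yloxy]methyl}-1,2,3-trimethoxybenzene | C[C@H](OCc1cc(OC)c(OC)c(OC)c1)C=C | intermediate
5 | {[(2S)-but-3-en-2-yloxy](3,4,5-trimethoxyphenyl)methyl}lithium (benzylic carbon configurationally labile) | C[C@H](OC([Li])c1cc(OC)c(OC)c(OC)c1)C=C | intermediate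
6 | lithium (1R,3E)-1-(3,4,5-trimethoxyphenyl)pent-3-en-1-olate | C/C=C/C[C@@H]([O-])c1cc(OC)c(OC)c(OC)c1.[Li+] | intermediate
7 | (1R,3E)-1-(3,4,5-trimethoxyphenyl)pent-3-en-1-ol | C/C=C/C[C@@H](O)c1cc(OC)c(OC)c(OC)c1 | intermediate
8 | 3,4,5-trimethoxyphenol | COc1cc(O)cc(OC)c1OC | starting material
9 | {[(1R,3E)-1-(3,4,5-trimethoxyphenyl)pent-3-en-1-yl]oxy}(triphenyl)phosphonium 3,4,5-trimethoxyphenolate | C/C=C/C[C@@H](O[P+](c1ccccc1)(c1ccccc1)c1ccccc1)c1cc(OC)c(OC)c(OC)c1.[O-]c1cc(OC)c(OC)c(OC)c1 | intermediate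
10 | 1,2,3-trimethoxy-5-[(1S,3E)-1-(3,4,5-trimethoxyphenoxy)pent-3-en-1-yl]benzene | C/C=C/C[C@H](Oc1cc(OC)c(OC)c(OC)c1)c1cc(OC)c(OC)c(OC)c1 | intermediate
11 | (3S)-3-(3,4,5-trimethoxyphenoxy)-3-(3,4,5-trimethoxyphenyl)propanal | O=CC[C@H](Oc1cc(OC)c(OC)c(OC)c1)c1cc(OC)c(OC)c(OC)c1 | intermediate
12 | (3S)-3-(3,4,5-trimethoxyphenoxy)-3-(3,4,5-trimethoxyphenyl)propanoic acid | OC(=O)C[C@H](Oc1cc(OC)c(OC)c(OC)c1)c1cc(OC)c(OC)c(OC)c1 | intermediate
13 | (3S)-3-(3,4,5-trimethoxyphenoxy)-3-(3,4,5-trimethoxyphenyl)propanoic trifluoroacetic anhydride | O=C(C[C@H](Oc1cc(OC)c(OC)c(OC)c1)c1cc(OC)c(OC)c(OC)c1)OC(=O)C(F)(F)F | intermediate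
14 | (2S)-5,6,7-trimethoxy-2-(3,4,5-trimethoxyphenyl)-2,3-dihydro-4H-chromen-4-one | COc1cc([C@@H]2CC(=O)c3c(cc(OC)c(OC)c3OC)O2)cc(OC)c1OC | target

**Step count and risks**
Total step count: 5. Longest linear sequence: 5 (from 1 or 2 to 14).

Risk 1, step 2. n-BuLi may lithiate the ring next to a methoxy group or give [1,2]-shift instead of clean benzylic deprotonation, and any (Z)-alkene formed carries eroded configuration. The fallback makes the same carbanion without a base. It sets out from 2: NaSPh in DMF gives 1,2,3-trimethoxy-5-[(phenylsulfanyl)methyl]benzene F1. NCS in CH2Cl2 at 0 °C gives 5-[chloro(phenylsulfanyl)methyl]-1,2,3-trimethoxybenzene F2. Alcohol 1 with i-Pr2NEt gives the O,S-acetal 5-{[(2S)-but-3-en-2-yloxy](phenylsulfanyl)methyl}-1,2,3-trimethoxybenzene F3, and both epimers at the acetal carbon are usable. Reductive lithiation with LiC10H8 (lithium naphthalenide, 2.2 equiv, THF, −78 °C) cleaves the C–S bond to organolithium 5, which rearranges as before, and the route is rejoined at 7.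

Risk 2, step 3. The activated benzylic, homoallylic alcohol may eliminate to the aryl diene or partly ionise, lowering yield or ee. The fallback forms the C–O bond at the aryl carbon, with retention at the stereocentre. It sets out from 2, which is etherified as in step 1 with bought (R)-but-3-en-2-ol to give 5-{[(2R)-but-3-en-2-yloxy]methyl}-1,2,3-trimethoxybenzene F4. Rearrangement as in step 2 gives (1S,3E)-1-(3,4,5-trimethoxyphenyl)pent-3-en-1-ol F5. Ullmann-type O-arylation of F5 with 5-iodo-1,2,3-trimethoxybenzene (CuI 10 mol%, 3,4,7,8-tetramethyl-1,10-phenanthroline, Cs2CO3, toluene, 110 °C) gives 10, where the route is rejoined.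

Risk 3, step 4. KHSO5 may oxidise the tetra-oxygenated ring, or the β-aryloxy aldehyde may lose the phenol before it is oxidised. The fallback cleaves stepwise without a peroxy oxidant. It sets out from 10: OsO4 (cat.) with NMO in acetone/H2O gives (5S)-5-(3,4,5-trimethoxyphenoxy)-5-(3,4,5-trimethoxyphenyl)pentane-2,3-diol F6, a mixture of the (2R,3R) and (2S,3S) diastereomers that does not matter. NaIO4 in THF/H2O at 0 °C cleaves it to aldehyde 11. This is oxidised crude with NaClO2, NaH2PO4 and 2-methyl-2-butene in t-BuOH/H2O, and the route is rejoined at 12.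

**Further compounds**
F1 | step 2 | 1,2,3-trimethoxy-5-[(phenylsulfanyl)methyl]benzene | COc1cc(CSc2ccccc2)cc(OC)c1OC
F2 | step 2 | 5-[chloro(phenylsulfanyl)methyl]-1,2,3-trimethoxybenzene (racemic) | COc1cc(C(Cl)Sc2ccccc2)cc(OC)c1OC
F3 | step 2 | 5-{[(2S)-but-3-en-2-yloxy](phenylsulfanyl)methyl}-1,2,3-trimethoxybenzene (both epimers at the acetal carbon) | C[C@H](OC(Sc1ccccc1)c1cc(OC)c(OC)c(OC)c1)C=C
F4 | step 3 | 5-{[(2R)-but-3-en-2-yloxy]methyl}-1,2,3-trimethoxybenzene | C[C@@H](OCc1cc(OC)c(OC)c(OC)c1)C=C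
F5 | step 3 | (1S,3E)-1-(3,4,5-trimethoxyphenyl)pent-3-en-1-ol | C/C=C/C[C@H](O)c1cc(OC)c(OC)c(OC)c1
F6 | step 4 | (5S)-5-(3,4,5-trimethoxyphenoxy)-5-(3,4,5-trimethoxyphenyl)pentane-2,3-diol (diastereomer mixture at C2 and C3) | CC(O)C(O)C[C@H](Oc1cc(OC)c(OC)c(OC)c1)c1cc(OC)c(OC)c(OC)c1
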